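**Plan**
- Enabling feature: in the 19-membered carbocycle the methyl-bearing carbon on thiolane C3 lies one CH2 away from the isolated E-alkene. With CH3 read as CO2H this is a γ,δ-unsaturated acid, i.e. the Ireland–Claisen product of an ester between that carboxyl and the neighbouring vinyl carbinol.
- Bonds cut, in retrosynthetic order: the C(CO2H)–CH2 bond together with the E-alkene (transannular [3,3]); the lactone C–O bond; the C–C bond joining the two alkenes of the diene; the bond from tetronate C3 to the carbinol carbon.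
- Forward ring order: cyclohexene (Diels–Alder), tetronate (Dieckmann), thiolane (sulfa-Michael/Michael cascade), 19-membered lactone, then the [3,3] shift turns the lactone into the 19-membered carbocycle.
- After the key step: CO2H to CH3, oxidation to the acyl ketone and α-keto acid, deprotection.
- Stereochemistry: spiro and ring centres from the (R)-lactic-acid-derived dienophile (exo, anti to t-Bu); thiolane C2 from (S)-glyceraldehyde acetonide (Felkin–Anh addition, Mitsunobu inversion), C3 and C4 relayed from C2 and the amine catalyst; both chain carbinols from a (4R,6S)-dioxane building block; the methyl-bearing centre and the E-alkene from the chair Claisen.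

Key step: step 28

Assumption: compounds 7, 15 and 24 are taken as purchased; the carbinol carbon between tetronate and thiolane is carried as both epimers (drawn without descriptor) because it becomes a ketone in step 33, and the dioxolane centre (S here) is likewise destroyed later.

**Fragment A: spirotetronate (steps 1–8)**

Step 1
Reactants: 1 (R)-lactic acid
Product: 2 (2R,5R)-2-tert-butyl-5-methyl-1,3-dioxolan-4-one
Conditions: t-BuCHO, p-TsOH (cat.), H2SO4 (cat.), pentane, reflux with water separator; recrystallisation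
Reagents that add atoms: pivalaldehyde CC(C)(C)C=O
Why: Acid-catalysed acetalisation of the α-hydroxy acid should give the dioxolanone, the cis isomer (new acetal centre R) being thermodynamically favoured and crystalline.

Step 2
Reactants: 2 (2R,5R)-2-tert-butyl-5-methyl-1,3-dioxolan-4-one
Product: 4 (2R)-2-tert-butyl-5-methylidene-1,3-dioxolan-4-one, via bromide 3 (not isolated)
Conditions: N-bromosuccinimide, AIBN, cyclohexane, reflux; then Et3N, CH2Cl2, 0 °C to rt
Reagents that add atoms: none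
Why: Radical bromination of the captodative C5–H followed by E2 dehydrobromination should give the exo-methylene dienophile with the acetal centre untouched.

Step 3
Reactants: 5 but-3-yn-1-ol
Product: 6 1-[(but-3-yn-1-yloxy)methyl]-4-methoxybenzene
Conditions: NaH, 4-MeOC6H4CH2Cl, Bu4NI (cat.), THF/DMF, 0 °C to rt
Reagents that add atoms: 4-methoxybenzyl chloride COc1ccc(CCl)cc1
Why: Williamson etherification of the alkoxide, the O–H being far more acidic than the alkyne C–H.

Step 4
Reactants: 6 1-[(but-3-yn-1-yloxy)methyl]-4-methoxybenzene; 7 (E)-2-bromobut-2-ene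
Product: 9 (3E,5E)-5-methylhepta-3,5-dien-1-yl 4-methoxybenzyl ether, via alkenylboronate 8 (not isolated)
Conditions: catecholborane, neat, 70 °C; then 7, Pd(PPh3)4 (3 mol %), 2 M NaOH, THF, 65 °C
Reagents that add atoms: none
Why: syn-Hydroboration gives the E-alkenylboronate and Suzuki–Miyaura coupling proceeds with retention at both sp2 carbons, which fixes the E,E-diene.

Step 5
Reactants: 9 (3E,5E)-5-methylhepta-3,5-dien-1-yl 4-methoxybenzyl ether; 4 (2R)-2-tert-butyl-5-methylidene-1,3-dioxolan-4-one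
Product: 10 spiro Diels–Alder adduct (2R,5S,6R,9R)
Conditions: toluene, BHT (cat.), 90 °C, sealed tube
Reagents that add atoms: none
Why: Diels–Alder cycloaddition in which the dienophile CH2 bonds to the methyl-bearing diene terminus ("para" to the 2-methyl group) and the diene approaches anti to tert-butyl with the lactone carbonyl exo, which should set the spiro centre (S) and both ring centres (6R,9R).

Step 6
Reactants: 10 spiro Diels–Alder adduct
Product: 11 methyl (1S,2R,5R)-1-hydroxy-2-[2-(4-methoxybenzyloxy)ethyl]-4,5-dimethylcyclohex-3-ene-1-carboxylate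
Conditions: K2CO3, MeOH, rt
Reagents that add atoms: methanol CO
Why: Methanolysis of the acylal-type lactone releases pivalaldehyde and leaves the tertiary α-hydroxy methyl ester without touching a stereocentre.

Step 7
Reactants: 11 tertiary α-hydroxy ester
Product: 12 methyl (1S,2R,5R)-1-acetoxy-2-[2-(4-methoxybenzyloxy)ethyl]-4,5-dimethylcyclohex-3-ene-1-carboxylate
Conditions: Ac2O, Et3N, DMAP, CH2Cl2, rt
Reagents that add atoms: acetic anhydride CC(=O)OC(C)=O
Why: DMAP-catalysed acylation of the tertiary alcohol installs the acetate needed for the Dieckmann closure.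

Step 8
Reactants: 12 α-acetoxy ester
Product: 14 (5S,6R,9R)-4-methoxy-6-[2-(4-methoxybenzyloxy)ethyl]-8,9-dimethyl-1-oxaspiro[4.5]deca-3,7-dien-2-one, via lithium tetronate 13 (not isolated)
Conditions: LiN(SiMe3)2 (2.5 equiv), THF/HMPA, −78 to 0 °C; then MeOTf, 0 °C
Reagents that add atoms: methyl trifluoromethanesulfonate COS(=O)(=O)C(F)(F)F
Why: Dieckmann condensation of the acetate enolate onto the neighbouring methyl ester closes the five-membered tetronate ring and the tetronate anion is O-methylated at O4 by the hard methylating agent.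

**Fragment B: thiolane aldehyde (steps 9–12)**

Step 9
Reactants: 15 (S)-2,2-dimethyl-1,3-dioxolane-4-carbaldehyde; 16 methyl propiolate
Product: 17 methyl (4R)-4-[(4S)-2,2-dimethyl-1,3-dioxolan-4-yl]-4-hydroxybut-2-ynoate
Conditions: 16, LiN(iPr)2, THF, −78 °C; then 15, −78 °C; AcOH quench
Reagents that add atoms: none
Why: Felkin–Anh addition of the lithium acetylide anti to the dioxolane C–O bond should favour the anti (4R) carbinol, and the minor syn isomer is removed by chromatography.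

Step 10
Reactants: 17 ynoate carbinol
Product: 18 methyl (2E,4R)-4-[(4S)-2,2-dimethyl-1,3-dioxolan-4-yl]-4-hydroxybut-2-enoate
Conditions: NaAlH2(OCH2CH2OMe)2, THF, −72 °C
Reagents that add atoms: none
Why: Hydroxyl-directed trans-hydroalumination of the γ-hydroxy ynoate and protonation give the E-enoate, the ester being inert at this temperature.

Step 11
Reactants: 18 γ-hydroxy enoate
Product: 19 methyl (2E,4S)-4-(acetylsulfanyl)-4-[(4S)-2,2-dimethyl-1,3-dioxolan-4-yl]but-2-enoate
Conditions: PPh3, i-PrO2CN=NCO2i-Pr, AcSH, THF, 0 °C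
Reagents that add atoms: thioacetic acid CC(=O)S
Why: Mitsunobu displacement by thioacetate proceeds by SN2 with inversion at the allylic carbinol (SN2' attack at the ester α-carbon is polarity-mismatched), which sets the sulfur-bearing centre (S).

Step 12
Reactants: 19 thioacetate; 20 acrolein
Product: 23 methyl 2-[(2S,3S,4R)-2-[(4S)-2,2-dimethyl-1,3-dioxolan-4-yl]-4-formylthiolan-3-yl]acetate, via thiol 21 (not isolated), via sulfanyl aldehyde 22 (not isolated)
Conditions: N2H4·AcOH, DMF, 0 °C, extractive work-up; then 20, (S)-2-[diphenyl(trimethylsilyloxy)methyl]pyrrolidine (20 mol %), PhCO2H (20 mol %), toluene, 0 °C to rt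
Reagents that add atoms: none
Why: Organocatalytic sulfa-Michael/Michael cascade in which the freed thiol adds to the iminium ion of acrolein and the resulting enamine closes the thiolane by 5-exo-trig addition to the enoate; C3 should form trans to the pseudo-equatorial dioxolanyl group on C2, the S-configured amine directs the matching enamine face for C4, and C4 can in any case equilibrate to the all-trans isomer.

**Fragment C: iodo dienol (steps 13–19)**

Step 13
Reactants: 24 tert-butyl 2-[(4R,6S)-6-(hydroxymethyl)-2,2-dimethyl-1,3-dioxan-4-yl]acetate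
Product: 25 tert-butyl 2-[(4R,6S)-6-formyl-2,2-dimethyl-1,3-dioxan-4-yl]acetate
Conditions: (COCl)2, DMSO, CH2Cl2, −78 °C; Et3N
Reagents that add atoms: none
Why: Swern oxidation of the primary alcohol at low temperature should not epimerise the α-alkoxy aldehyde.

Step 14
Reactants: 25 dioxane aldehyde
Product: 26 tert-butyl 2-[(4R,6S)-6-ethenyl-2,2-dimethyl-1,3-dioxan-4-yl]acetate
Conditions: Ph3PCH3Br, KN(SiMe3)2, THF, −78 to 0 °C
Reagents that add atoms: methyltriphenylphosphonium bromide C[P+](c1ccccc1)(c1ccccc1)c1ccccc1.[Br-]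
Why: Wittig methylenation with the salt-free ylide turns the formyl group into the vinyl group that later takes part in the [3,3] shift.

Step 15
Reactants: 26 vinyl dioxane ester
Product: 27 (4R,6S)-6-ethenyl-4-hydroxyoxan-2-one
Conditions: CF3CO2H, CH2Cl2, H2O (2 equiv), 0 °C to rt
Reagents that add atoms: none
Why: Acid removes the acetonide and the tert-butyl ester, and only the allylic hydroxyl can lactonise (six-membered ring), which differentiates the two carbinols.

Step 16
Reactants: 27 hydroxy lactone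
Product: 28 (4R,6S)-4-[(tert-butyldiphenylsilyl)oxy]-6-ethenyloxan-2-one
Conditions: t-BuPh2SiCl, imidazole, DMF, rt
Reagents that add atoms: tert-butyl(chloro)diphenylsilane CC(C)(C)[Si](Cl)(c1ccccc1)c1ccccc1
Why: Silylation of the free secondary alcohol with an acid-stable group that survives the later acetonide cleavage.

Step 17
Reactants: 28 silyl lactone
Product: 29 (4R,6S)-4-[(tert-butyldiphenylsilyl)oxy]-6-ethenyloxan-2-ol (anomers)
Conditions: i-Bu2AlH, CH2Cl2, −78 °C
Reagents that add atoms: none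
Why: Half-reduction of the lactone stops at the lactol because the tetrahedral aluminate is stable at −78 °C.

Step 18
Reactants: 29 lactol
Product: 30 (3S,5S)-5-[(tert-butyldiphenylsilyl)oxy]oct-1-en-7-yn-3-ol
Conditions: MeC(O)C(N2)P(O)(OMe)2, K2CO3, MeOH, 0 °C to rt
Reagents that add atoms: dimethyl (1-diazo-2-oxopropyl)phosphonate COP(=O)(OC)C(=[N+]=[N-])C(C)=O
Why: Ohira–Bestmann homologation of the open hydroxy aldehyde form gives the terminal alkyne and frees the allylic hydroxyl that was the lactone oxygen.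

Step 19
Reactants: 30 enynol
Product: 32 (3S,5S,7E)-5-[(tert-butyldiphenylsilyl)oxy]-8-iodoocta-1,7-dien-3-ol, via alkenylzirconocene 31 (not isolated)
Conditions: Cp2Zr(H)Cl (2.3 equiv), THF, rt; then I2, 0 °C
Reagents that add atoms: iodine II
Why: syn-Hydrozirconation of the terminal alkyne (faster than that of the vinyl group; one equivalent is consumed by the hydroxyl) and iodinolysis with retention give only the E-iodoalkene.

**Assembly and macrolactone (steps 20–27)**

Step 20
Reactants: 14 O-methyl spirotetronate; 23 thiolane aldehyde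
Product: 34 tetronate–thiolane carbinol (both epimers), via lithiated tetronate 33 (not isolated)
Conditions: 14, LiN(iPr)2 (1.05 equiv), THF, −78 °C; then 23, −78 °C; AcOH quench at −78 °C
Reagents that add atoms: none
Why: C3-lithiation of the 4-methoxyfuranone (no γ-hydrogen at the spiro centre) and 1,2-addition to the aldehyde at −78 °C leave the ester untouched, and the cold quench forestalls δ-lactonisation of the alkoxide.

Step 21
Reactants: 34 carbinol
Product: 35 triethylsilyl ether of 34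
Conditions: Et3SiOTf, 2,6-lutidine, CH2Cl2, −78 °C
Reagents that add atoms: triethylsilyl trifluoromethanesulfonate CC[Si](CC)(CC)OS(=O)(=O)C(F)(F)F
Why: Silyl triflate silylation of the hindered secondary alcohol masks the future acyl carbon so that the lactone is later the only enolisable carbonyl, with a group that falls together with the acetonide in step 32.

Step 22
Reactants: 35 silyl ether
Product: 36 primary alcohol (PMB removed)
Conditions: DDQ, CH2Cl2/pH 7 buffer, 0 °C
Reagents that add atoms: none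
Why: Oxidative cleavage of the electron-rich benzyl ether by DDQ under buffered conditions should spare the thioether, the silyl ether and the acetonide.

Step 23
Reactants: 36 primary alcohol
Product: 37 aldehyde
Conditions: Dess–Martin periodinane, NaHCO3, CH2Cl2, 0 °C to rt
Reagents that add atoms: none
Why: Dess–Martin oxidation of the primary alcohol under buffered conditions does not oxidise the sulfide.

Step 24
Reactants: 37 aldehyde
Product: 38 E-alkenylboronate
Conditions: CrCl2 (8 equiv), LiI (4 equiv), Cl2CHBpin, THF, rt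
Reagents that add atoms: 2-(dichloromethyl)-4,4,5,5-tetramethyl-1,3,2-dioxaborolane CC1(C)OB(C(Cl)Cl)OC1(C)C
Why: Takai–Utimoto borylolefination through a geminal dichromium reagent adds to the aldehyde and eliminates to the E-alkenylboronate while esters, lactone, silyl ether and thioether are tolerated.

Step 25
Reactants: 38 E-alkenylboronate; 32 iodo dienol
Product: 39 E,E-diene seco ester
Conditions: PdCl2(dppf) (10 mol %), Ph3As, Cs2CO3, DMF/THF/H2O, rt
Reagents that add atoms: none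
Why: Suzuki–Miyaura coupling of two E-configured sp2 partners with retention gives the skipped E,E-diene in the presence of the free allylic alcohol.

Step 26
Reactants: 39 seco ester
Product: 40 seco acid
Conditions: Me3SnOH, 1,2-dichloroethane, 70 °C; 0.05 M HCl work-up at 0 °C
Reagents that add atoms: trimethyltin hydroxide C[Sn](C)(C)O
Why: Tin hydroxide hydrolysis is selective for the unhindered methyl ester and should leave the spiro butenolide, the enol ether and the silyl ethers intact.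

Step 27
Reactants: 40 seco acid
Product: 42 19-membered vinyl macrolactone, via mixed anhydride 41 (not isolated)
Conditions: 2,4,6-Cl3C6H2COCl, Et3N, THF, rt; then slow addition to DMAP, toluene, 80 °C, high dilution
Reagents that add atoms: none
Why: Yamaguchi macrolactonisation, in which the acylpyridinium formed from the mixed anhydride is captured by the secondary allylic alcohol under high dilution with retention at the carbinol.

**Key step (step 28)**

Step 28
Reactants: 42 19-membered vinyl macrolactone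
Product: 45 19-membered carbocyclic acid, via silyl ketene acetal 43 (not isolated), via silyl ester 44 (not isolated)
Conditions: Me3SiCl/Et3N (premixed, excess), THF, −78 °C; LiN(iPr)2 added slowly, −78 °C; then rt to 60 °C; aqueous citric acid work-up
Reagents that add atoms: none
Why: LiN(iPr)2 in THF with Me3SiCl present converts the lactone, the only enolisable carbonyl of 42, into the E(O) silyl ketene acetal 43 (thiolane carbon cis to the ring oxygen), which undergoes an Ireland–Claisen [3,3]-sigmatropic shift on warming; the closest known reaction type is the rearrangement of silyl ketene acetals of vinyl-substituted lactones to cycloalkene carboxylic acids. The 19-membered carbocycle closes transannularly, by C–C bond formation between the ketene acetal carbon and the vinyl terminus in a six-membered cyclic transition state while the lactone C–O bond breaks, so the ester O and C=O leave the ring, the two vinyl carbons enter it and the ring size is conserved. The new stereocentre (carboxyl-bearing carbon, S) is set by chirality transfer from the S-configured allylic carbinol through a chair with the ring tether equatorial on the carbinol carbon, combined with the E(O) geometry of the ketene acetal. The same chair delivers the E-alkene. The step needs chair over boat and E(O) over Z(O) enolisation; the first is expected because a ring of this size imposes none of the constraints that force small lactones through a boat, the second from kinetic deprotonation in THF without HMPA. Mild acid work-up cleaves the silyl ester 44 without touching the other silyl ethers.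

**Endgame (steps 29–36)**

Step 29
Reactants: 45 carbocyclic acid
Product: 47 primary alcohol, via mixed carbonic anhydride 46 (not isolated)
Conditions: i-BuOCOCl, N-methylmorpholine, THF, −15 °C; then NaBH4, THF/H2O, 0 °C
Reagents that add atoms: none
Why: Activation as the mixed carbonic anhydride lets NaBH4 reduce only the carboxyl group, the vinylogous carbonate of the tetronate and the alkenes being inert.

Step 30
Reactants: 47 primary alcohol
Product: 48 primary iodide
Conditions: I2, PPh3, imidazole, CH2Cl2, 0 °C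
Reagents that add atoms: iodine II
Why: Appel-type iodination through the alkoxyphosphonium ion displaces at CH2 only, and the iodide is used at once because the ring sulfur could alkylate intramolecularly on standing.

Step 31
Reactants: 48 primary iodide
Product: 49 C-methyl macrocycle
Conditions: Bu3SnH, Et3B, air (trace), toluene, 0 °C to rt
Reagents that add atoms: none
Why: Radical-chain reduction of the primary iodide at low temperature, the 4-pentenyl-type radical being too slow to cyclise before hydrogen transfer.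

Step 32
Reactants: 49 C-methyl macrocycle
Product: 50 triol
Conditions: AcOH/THF/H2O (3:1:1), 45 °C
Reagents that add atoms: none
Why: Mild aqueous acid removes the triethylsilyl ether and the terminal isopropylidene acetal while the tert-butyldiphenylsilyl ether and the tetronate enol ether survive.

Step 33
Reactants: 50 triol
Product: 51 acyl ketone keto aldehyde
Conditions: (COCl)2, DMSO, CH2Cl2, −78 °C; Et3N, −78 to −20 °C
Reagents that add atoms: none
Why: Swern oxidation turns the carbinol next to the tetronate into the acyl ketone and the vicinal diol into the α-keto aldehyde without glycol cleavage or S-oxidation, and thiolane C2 and C4, now α to carbonyls, should settle in the all-trans arrangement.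

Step 34
Reactants: 51 keto aldehyde
Product: 52 α-keto acid
Conditions: NaClO2, NaH2PO4, 2-methylbut-2-ene (large excess), t-BuOH/H2O, 0 °C
Reagents that add atoms: sodium chlorite [Na+].[O-]Cl=O
Why: Pinnick oxidation of the aldehyde, with the alkene scavenger removing hypochlorite before it reaches the thioether or the polyene.

Step 35
Reactants: 52 α-keto acid
Product: 53 O-methyl target
Conditions: HF·pyridine, pyridine, THF, rt
Reagents that add atoms: none
Why: Fluoride cleavage of the Si–O bond frees the ring carbinol under buffered, non-basic conditions.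

Step 36
Reactants: 53 O-methyl target
Product: 54 target CNP0224658.3
Conditions: LiCl, DMSO, 50 °C; then dilute HCl
Reagents that add atoms: none
Why: SN2 demethylation by chloride works because the 3-acyltetronate is an excellent leaving group, and acidification liberates the acyl tetronic acid.

**Compound list**

1 | (R)-lactic acid | C[C@@H](O)C(=O)O | starting material
2 | (2R,5R)-2-tert-butyl-5-methyl-1,3-dioxolan-4-one (cis) | C[C@H]1O[C@@H](C(C)(C)C)OC1=O | intermediate
3 | (2S,5S)-5-bromo-2-tert-butyl-5-methyl-1,3-dioxolan-4-one (Br trans to t-Bu) | C[C@@]1(Br)O[C@@H](C(C)(C)C)OC1=O | intermediate (not isolated)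
4 | (2R)-2-tert-butyl-5-methylidene-1,3-dioxolan-4-one | C=C1O[C@@H](C(C)(C)C)OC1=O | intermediate
5 | but-3-yn-1-ol | C#CCCO | starting material
6 | 1-[(but-3-yn-1-yloxy)methyl]-4-methoxybenzene | C#CCCOCc1ccc(OC)cc1 | intermediate
7 | (E)-2-bromobut-2-ene | C/C=C(/Br)C | starting material
8 | 2-[(1E)-4-(4-methoxybenzyloxy)but-1-en-1-yl]-1,3,2-benzodioxaborole | COc1ccc(COCC/C=C/B2Oc3ccccc3O2)cc1 | intermediate (not isolated)
9 | 1-methoxy-4-({[(3E,5E)-5-methylhepta-3,5-dien-1-yl]oxy}methyl)benzene | C/C=C(C)/C=C/CCOCc1ccc(OC)cc1 | intermediate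
10 | (2R,5S,6R,9R)-2-tert-butyl-6-[2-(4-methoxybenzyloxy)ethyl]-8,9-dimethyl-1,3-dioxaspiro[4.5]dec-7-en-4-one | CC1=C[C@@H](CCOCc3ccc(OC)cc3)[C@]2(C[C@H]1C)O[C@@H](C(C)(C)C)OC2=O | intermediate
11 | methyl (1S,2R,5R)-1-hydroxy-2-[2-(4-methoxybenzyloxy)ethyl]-4,5-dimethylcyclohex-3-ene-1-carboxylate | CC1=C[C@@H](CCOCc2ccc(OC)cc2)[C@@](O)(C[C@H]1C)C(=O)OC | intermediate
12 | methyl (1S,2R,5R)-1-acetoxy-2-[2-(4-methoxybenzyloxy)ethyl]-4,5-dimethylcyclohex-3-ene-1-carboxylate | CC1=C[C@@H](CCOCc2ccc(OC)cc2)[C@@](OC(C)=O)(C[C@H]1C)C(=O)OC | intermediate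
13 | lithium (5S,6R,9R)-6-[2-(4-methoxybenzyloxy)ethyl]-8,9-dimethyl-2-oxo-1-oxaspiro[4.5]deca-3,7-dien-4-olate | CC1=C[C@@H](CCOCc2ccc(OC)cc2)[C@]3(C[C@H]1C)OC(=O)C=C3[O-].[Li+] | intermediate (not isolated)
14 | (5S,6R,9R)-4-methoxy-6-[2-(4-methoxybenzyloxy)ethyl]-8,9-dimethyl-1-oxaspiro[4.5]deca-3,7-dien-2-one | CC1=C[C@@H](CCOCc2ccc(OC)cc2)[C@]3(C[C@H]1C)OC(=O)C=C3OC | intermediate
15 | (S)-2,2-dimethyl-1,3-dioxolane-4-carbaldehyde | O=C[C@@H]1COC(C)(C)O1 | starting material
16 | methyl propiolate | C#CC(=O)OC | starting material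
17 | methyl (4R)-4-[(4S)-2,2-dimethyl-1,3-dioxolan-4-yl]-4-hydroxybut-2-ynoate | COC(=O)C#C[C@@H](O)[C@@H]1COC(C)(C)O1 | intermediate
18 | methyl (2E,4R)-4-[(4S)-2,2-dimethyl-1,3-dioxolan-4-yl]-4-hydroxybut-2-enoate | COC(=O)/C=C/[C@@H](O)[C@@H]1COC(C)(C)O1 | intermediate
19 | methyl (2E,4S)-4-(acetylsulfanyl)-4-[(4S)-2,2-dimethyl-1,3-dioxolan-4-yl]but-2-enoate | COC(=O)/C=C/[C@H](SC(C)=O)[C@@H]1COC(C)(C)O1 | intermediate
20 | acrolein | C=CC=O | starting material
21 | methyl (2E,4S)-4-[(4S)-2,2-dimethyl-1,3-dioxolan-4-yl]-4-sulfanylbut-2-enoate | COC(=O)/C=C/[C@H](S)[C@@H]1COC(C)(C)O1 | intermediate (not isolated)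
22 | methyl (2E,4S)-4-[(4S)-2,2-dimethyl-1,3-dioxolan-4-yl]-4-[(3-oxopropyl)sulfanyl]but-2-enoate | COC(=O)/C=C/[C@H](SCCC=O)[C@@H]1COC(C)(C)O1 | intermediate (not isolated)
23 | methyl 2-[(2S,3S,4R)-2-[(4S)-2,2-dimethyl-1,3-dioxolan-4-yl]-4-formylthiolan-3-yl]acetate (all-trans) | COC(=O)C[C@@H]1[C@@H]([C@@H]2COC(C)(C)O2)SC[C@H]1C=O | intermediate
24 | tert-butyl 2-[(4R,6S)-6-(hydroxymethyl)-2,2-dimethyl-1,3-dioxan-4-yl]acetate | CC(C)(C)OC(=O)C[C@H]1C[C@@H](CO)OC(C)(C)O1 | starting material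
25 | tert-butyl 2-[(4R,6S)-6-formyl-2,2-dimethyl-1,3-dioxan-4-yl]acetate | CC(C)(C)OC(=O)C[C@H]1C[C@@H](C=O)OC(C)(C)O1 | intermediate
26 | tert-butyl 2-[(4R,6S)-6-ethenyl-2,2-dimethyl-1,3-dioxan-4-yl]acetate | CC(C)(C)OC(=O)C[C@H]1C[C@@H](C=C)OC(C)(C)O1 | intermediate
27 | (4R,6S)-6-ethenyl-4-hydroxyoxan-2-one | O=C1C[C@H](O)C[C@@H](C=C)O1 | intermediate
28 | (4R,6S)-4-[(tert-butyldiphenylsilyl)oxy]-6-ethenyloxan-2-one | O=C1C[C@H](O[Si](c2ccccc2)(c2ccccc2)C(C)(C)C)C[C@@H](C=C)O1 | intermediate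
29 | (4R,6S)-4-[(tert-butyldiphenylsilyl)oxy]-6-ethenyloxan-2-ol (anomers) | OC1C[C@H](O[Si](c2ccccc2)(c2ccccc2)C(C)(C)C)C[C@@H](C=C)O1 | intermediate
30 | (3S,5S)-5-[(tert-butyldiphenylsilyl)oxy]oct-1-en-7-yn-3-ol | C#CC[C@H](O[Si](c1ccccc1)(c1ccccc1)C(C)(C)C)C[C@@H](C=C)O | intermediate
31 | E-alkenyl(chloro)zirconocene of 30 with the hydroxyl as its chlorozirconocene alkoxide | Cl[Zr](C1C=CC=C1)(C1C=CC=C1)/C=C/C[C@H](O[Si](c2ccccc2)(c2ccccc2)C(C)(C)C)C[C@@H](C=C)O[Zr](Cl)(C1C=CC=C1)C1C=CC=C1 | intermediate (not isolated)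
32 | (3S,5S,7E)-5-[(tert-butyldiphenylsilyl)oxy]-8-iodoocta-1,7-dien-3-ol | I/C=C/C[C@H](O[Si](c1ccccc1)(c1ccccc1)C(C)(C)C)C[C@@H](C=C)O | intermediate
33 | 3-lithio derivative of 14 | CC1=C[C@@H](CCOCc2ccc(OC)cc2)[C@]3(C[C@H]1C)OC(=O)C([Li])=C3OC | intermediate (not isolated)
34 | methyl 2-[(2S,3S,4R)-2-[(4S)-2,2-dimethyl-1,3-dioxolan-4-yl]-4-{hydroxy[(5S,6R,9R)-4-methoxy-6-[2-(4-methoxybenzyloxy)ethyl]-8,9-dimethyl-2-oxo-1-oxaspiro[4.5]deca-3,7-dien-3-yl]methyl}thiolan-3-yl]acetate (both carbinol epimers) | CC1=C[C@@H](CCOCc2ccc(OC)cc2)[C@]3(C[C@H]1C)OC(=O)C(=C3OC)C(O)[C@@H]4CS[C@H]([C@@H]5COC(C)(C)O5)[C@H]4CC(=O)OC | intermediate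
35 | triethylsilyl ether of 34 at the carbinol | CC1=C[C@@H](CCOCc2ccc(OC)cc2)[C@]3(C[C@H]1C)OC(=O)C(=C3OC)C(O[Si](CC)(CC)CC)[C@@H]4CS[C@H]([C@@H]5COC(C)(C)O5)[C@H]4CC(=O)OC | intermediate
36 | 35 with the PMB ether cleaved (2-hydroxyethyl side chain on the cyclohexene) | CC1=C[C@@H](CCO)[C@]3(C[C@H]1C)OC(=O)C(=C3OC)C(O[Si](CC)(CC)CC)[C@@H]4CS[C@H]([C@@H]5COC(C)(C)O5)[C@H]4CC(=O)OC | intermediate
37 | aldehyde from 36 (2-oxoethyl side chain) | CC1=C[C@@H](CC=O)[C@]3(C[C@H]1C)OC(=O)C(=C3OC)C(O[Si](CC)(CC)CC)[C@@H]4CS[C@H]([C@@H]5COC(C)(C)O5)[C@H]4CC(=O)OC | intermediate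
38 | E-alkenyl pinacol boronate from 37 (side chain CH2–CH=CH–Bpin) | CC1=C[C@@H](C/C=C/B2OC(C)(C)C(C)(C)O2)[C@]3(C[C@H]1C)OC(=O)C(=C3OC)C(O[Si](CC)(CC)CC)[C@@H]4CS[C@H]([C@@H]5COC(C)(C)O5)[C@H]4CC(=O)OC | intermediate
39 | seco methyl ester: 38 coupled with 32 (side chain CH2–(E)CH=CH–(E)CH=CH–CH2–CH(OSiPh2t-Bu)–CH2–CH(OH)–CH=CH2, both carbinols S) | CC1=C[C@@H](C/C=C/C=C/C[C@H](O[Si](c2ccccc2)(c2ccccc2)C(C)(C)C)C[C@@H](C=C)O)[C@]3(C[C@H]1C)OC(=O)C(=C3OC)C(O[Si](CC)(CC)CC)[C@@H]4CS[C@H]([C@@H]5COC(C)(C)O5)[C@H]4CC(=O)OC | intermediate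
40 | seco acid (39 with CO2H in place of CO2Me) | CC1=C[C@@H](C/C=C/C=C/C[C@H](O[Si](c2ccccc2)(c2ccccc2)C(C)(C)C)C[C@@H](C=C)O)[C@]3(C[C@H]1C)OC(=O)C(=C3OC)C(O[Si](CC)(CC)CC)[C@@H]4CS[C@H]([C@@H]5COC(C)(C)O5)[C@H]4CC(=O)O | intermediate
41 | mixed anhydride of 40 with 2,4,6-trichlorobenzoic acid | CC1=C[C@@H](C/C=C/C=C/C[C@H](O[Si](c2ccccc2)(c2ccccc2)C(C)(C)C)C[C@@H](C=C)O)[C@]3(C[C@H]1C)OC(=O)C(=C3OC)C(O[Si](CC)(CC)CC)[C@@H]4CS[C@H]([C@@H]5COC(C)(C)O5)[C@H]4CC(=O)OC(=O)c2c(Cl)cc(Cl)cc2Cl | intermediate (not isolated)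
42 | 19-membered vinyl macrolactone: lactone between the thiolane-3-acetic acid and the (S)-vinyl carbinol; ring (S)-OSiPh2t-Bu carbinol, OSiEt3 carbinol (both epimers), (S)-acetonide, O-methyl spirotetronate; other centres as in 54 | CC1=C[C@H]2C/C=C/C=C/C[C@H](O[Si](c5ccccc5)(c5ccccc5)C(C)(C)C)C[C@@H](C=C)OC(=O)C[C@@H]3[C@@H]([C@@H]4COC(C)(C)O4)SC[C@H]3C(O[Si](CC)(CC)CC)C3=C(OC)[C@@]2(C[C@H]1C)OC3=O | intermediate (key-step precursor)
43 | E(O) trimethylsilyl ketene acetal of 42 (thiolane carbon cis to the ring oxygen) | CC1=C[C@H]2C/C=C/C=C/C[C@H](O[Si](c5ccccc5)(c5ccccc5)C(C)(C)C)C[C@@H](C=C)O/C(O[Si](C)(C)C)=C\[C@@H]3[C@@H]([C@@H]4COC(C)(C)O4)SC[C@H]3C(O[Si](CC)(CC)CC)C3=C(OC)[C@@]2(C[C@H]1C)OC3=O | intermediate (not isolated)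
44 | trimethylsilyl ester of 45 | CC1=C[C@H]2C/C=C/C=C/C[C@H](O[Si](c5ccccc5)(c5ccccc5)C(C)(C)C)C/C=C/C[C@H](C(=O)O[Si](C)(C)C)[C@@H]3[C@@H]([C@@H]4COC(C)(C)O4)SC[C@H]3C(O[Si](CC)(CC)CC)C3=C(OC)[C@@]2(C[C@H]1C)OC3=O | intermediate (not isolated)
45 | 19-membered carbocyclic acid: new E-alkene, (S)-CH(CO2H) on thiolane C3; protecting groups as in 42 | CC1=C[C@H]2C/C=C/C=C/C[C@H](O[Si](c5ccccc5)(c5ccccc5)C(C)(C)C)C/C=C/C[C@H](C(=O)O)[C@@H]3[C@@H]([C@@H]4COC(C)(C)O4)SC[C@H]3C(O[Si](CC)(CC)CC)C3=C(OC)[C@@]2(C[C@H]1C)OC3=O | intermediate (key-step product)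
46 | isobutyl carbonic mixed anhydride of 45 | CC1=C[C@H]2C/C=C/C=C/C[C@H](O[Si](c5ccccc5)(c5ccccc5)C(C)(C)C)C/C=C/C[C@H](C(=O)OC(=O)OCC(C)C)[C@@H]3[C@@H]([C@@H]4COC(C)(C)O4)SC[C@H]3C(O[Si](CC)(CC)CC)C3=C(OC)[C@@]2(C[C@H]1C)OC3=O | intermediate (not isolated)
47 | primary alcohol (CH2OH in place of CO2H of 45) | CC1=C[C@H]2C/C=C/C=C/C[C@H](O[Si](c5ccccc5)(c5ccccc5)C(C)(C)C)C/C=C/C[C@H](CO)[C@@H]3[C@@H]([C@@H]4COC(C)(C)O4)SC[C@H]3C(O[Si](CC)(CC)CC)C3=C(OC)[C@@]2(C[C@H]1C)OC3=O | intermediate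
48 | primary iodide (CH2I in place of CH2OH of 47) | CC1=C[C@H]2C/C=C/C=C/C[C@H](O[Si](c5ccccc5)(c5ccccc5)C(C)(C)C)C/C=C/C[C@H](CI)[C@@H]3[C@@H]([C@@H]4COC(C)(C)O4)SC[C@H]3C(O[Si](CC)(CC)CC)C3=C(OC)[C@@]2(C[C@H]1C)OC3=O | intermediate
49 | C-methyl macrocycle (CH3 in place of CH2I of 48) | CC1=C[C@H]2C/C=C/C=C/C[C@H](O[Si](c5ccccc5)(c5ccccc5)C(C)(C)C)C/C=C/C[C@H](C)[C@@H]3[C@@H]([C@@H]4COC(C)(C)O4)SC[C@H]3C(O[Si](CC)(CC)CC)C3=C(OC)[C@@]2(C[C@H]1C)OC3=O | intermediate
50 | triol: 49 without the Et3Si group and the acetonide (1,2-diol on thiolane C2, carbinol next to the tetronate) | CC1=C[C@H]2C/C=C/C=C/C[C@H](O[Si](c5ccccc5)(c5ccccc5)C(C)(C)C)C/C=C/C[C@H](C)[C@@H]3[C@@H]([C@@H](O)CO)SC[C@H]3C(O)C3=C(OC)[C@@]2(C[C@H]1C)OC3=O | intermediate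
51 | acyl ketone with 2-oxoacetyl (keto aldehyde) group on thiolane C2 | CC1=C[C@H]2C/C=C/C=C/C[C@H](O[Si](c5ccccc5)(c5ccccc5)C(C)(C)C)C/C=C/C[C@H](C)[C@@H]3[C@@H](C(=O)C=O)SC[C@H]3C(=O)C3=C(OC)[C@@]2(C[C@H]1C)OC3=O | intermediate
52 | α-keto acid, still O-methylated and O-silylated | CC1=C[C@H]2C/C=C/C=C/C[C@H](O[Si](c5ccccc5)(c5ccccc5)C(C)(C)C)C/C=C/C[C@H](C)[C@@H]3[C@@H](C(=O)C(=O)O)SC[C@H]3C(=O)C3=C(OC)[C@@]2(C[C@H]1C)OC3=O | intermediate
53 | O-methyl ether of the target at the tetronate | CC1=C[C@H]2C/C=C/C=C/C[C@H](O)C/C=C/C[C@H](C)[C@@H]3[C@@H](C(=O)C(=O)O)SC[C@H]3C(=O)C3=C(OC)[C@@]2(C[C@H]1C)OC3=O | intermediate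
54 | CNP0224658.3 | CC1=C[C@H]2C/C=C/C=C/C[C@H](O)C/C=C/C[C@H](C)[C@@H]3[C@@H](C(=O)C(=O)O)SC[C@H]3C(=O)C3=C(O)[C@@]2(C[C@H]1C)OC3=O | target

**Step count and risks**

Total: 36 steps. Longest linear sequence: 23 steps (1, 2, 5–8, 20–36, from (R)-lactic acid).

Steps most likely to fail:

1. Step 28. What may go wrong: the transannular shift may pass through a boat or start from the Z(O) ketene acetal, either of which would give the epimer at the carboxyl-bearing carbon, or enolisation of the macrolactone may be slow and give way to decomposition. Fallback: the same [3,3] shift is run on an open-chain ester and the ring is closed afterwards at the diene. Setting out from 35, Me3SnOH hydrolysis gives the thiolane acetic acid F1. Esterification with iodo dienol 32 (EDC·HCl, DMAP, CH2Cl2) gives the allylic ester F2. LiN(iPr)2 with Me3SiCl/Et3N in THF at −78 °C gives the silyl ketene acetal F3, which on warming should rearrange through the unconstrained chair to the silyl ester F4 and, after mild acid work-up, the open-chain unsaturated acid F5, with the same S centre and E-alkene. DDQ then gives the primary alcohol F6, Dess–Martin oxidation the aldehyde F7, and CrCl2/LiI/Cl2CHBpin the alkenylboronate F8. An intramolecular Suzuki–Miyaura coupling (PdCl2(dppf), Ph3As, Cs2CO3, DMF/THF/H2O, high dilution) closes the 19-membered ring and comes back to the route at 45.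

2. Step 12. What may go wrong: intermolecular sulfa-Michael oligomerisation of thiol 21, or poor facial selectivity at C3 in the enamine ring closure. Fallback: C3 is set first by acyclic 1,2-induction and sulfur is introduced last by double displacement. Setting out from 18, Et3SiCl/imidazole gives the silyl ether F9. The cuprate made from 2-bromoallyl 4-methoxybenzyl ether (t-BuLi, CuI, Me3SiCl, THF, −78 °C) should add anti to the γ-silyloxy group and give the branched ester F10. Hydroboration (9-BBN, then NaBO3) gives the primary alcohol F11. HF·pyridine/pyridine gives the diol F12, which is mesylated at once (MsCl, Et3N, −20 °C) to forestall γ-lactonisation and gives the bis-mesylate F13. Na2S in DMF closes the ring by two SN2 displacements, with inversion at C2, to the thiolane ether F14. DDQ gives the thiolane alcohol F15, and SO3·pyridine/DMSO/i-Pr2NEt oxidation followed by DBU equilibration of the formyl-bearing carbon comes back to the route at 23.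

3. Step 34. What may go wrong: oxidation of the thioether to the sulfoxide by hypochlorite released from chlorite, or degradation of the hydrated keto aldehyde 51 before it is oxidised. Fallback: the three oxidations are done one at a time, without chlorite and without a keto aldehyde. Setting out from 50, MnO2 should oxidise only the carbinol next to the tetronate and give the diol ketone F16. TEMPO/PhI(OAc)2 in MeCN/H2O oxidises the primary alcohol to the hydroxy acid F17. Me3SiCHN2 gives the hydroxy ester F18, and Dess–Martin oxidation the keto ester F19. Me3SnOH hydrolysis of this activated ester comes back to the route at 52.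

**Further compounds**

F1 | step 28 | acid from 35 (CO2H in place of CO2Me) | CC1=C[C@@H](CCOCc2ccc(OC)cc2)[C@]3(C[C@H]1C)OC(=O)C(=C3OC)C(O[Si](CC)(CC)CC)[C@@H]4CS[C@H]([C@@H]5COC(C)(C)O5)[C@H]4CC(=O)O
F2 | step 28 | ester of F1 with the (S)-vinyl carbinol of 32 | CC1=C[C@@H](CCOCc2ccc(OC)cc2)[C@]3(C[C@H]1C)OC(=O)C(=C3OC)C(O[Si](CC)(CC)CC)[C@@H]4CS[C@H]([C@@H]5COC(C)(C)O5)[C@H]4CC(=O)O[C@H](C=C)C[C@@H](O[Si](c6ccccc6)(c6ccccc6)C(C)(C)C)C/C=C/I
F3 | step 28 | E(O) trimethylsilyl ketene acetal of F2 | CC1=C[C@@H](CCOCc2ccc(OC)cc2)[C@]3(C[C@H]1C)OC(=O)C(=C3OC)C(O[Si](CC)(CC)CC)[C@@H]4CS[C@H]([C@@H]5COC(C)(C)O5)[C@H]4/C=C(/O[Si](C)(C)C)O[C@H](C=C)C[C@@H](O[Si](c6ccccc6)(c6ccccc6)C(C)(C)C)C/C=C/I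
F4 | step 28 | trimethylsilyl ester of F5 | CC1=C[C@@H](CCOCc2ccc(OC)cc2)[C@]3(C[C@H]1C)OC(=O)C(=C3OC)C(O[Si](CC)(CC)CC)[C@@H]4CS[C@H]([C@@H]5COC(C)(C)O5)[C@H]4[C@@H](C(=O)O[Si](C)(C)C)C/C=C/C[C@@H](O[Si](c6ccccc6)(c6ccccc6)C(C)(C)C)C/C=C/I
F5 | step 28 | open-chain γ,δ-unsaturated acid (S at the carboxyl-bearing carbon, E-alkene, E-iodoalkene terminus) | CC1=C[C@@H](CCOCc2ccc(OC)cc2)[C@]3(C[C@H]1C)OC(=O)C(=C3OC)C(O[Si](CC)(CC)CC)[C@@H]4CS[C@H]([C@@H]5COC(C)(C)O5)[C@H]4[C@@H](C(=O)O)C/C=C/C[C@@H](O[Si](c6ccccc6)(c6ccccc6)C(C)(C)C)C/C=C/I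
F6 | step 28 | F5 with the PMB ether cleaved (primary alcohol) | CC1=C[C@@H](CCO)[C@]3(C[C@H]1C)OC(=O)C(=C3OC)C(O[Si](CC)(CC)CC)[C@@H]4CS[C@H]([C@@H]5COC(C)(C)O5)[C@H]4[C@@H](C(=O)O)C/C=C/C[C@@H](O[Si](c6ccccc6)(c6ccccc6)C(C)(C)C)C/C=C/I
F7 | step 28 | aldehyde from F6 | CC1=C[C@@H](CC=O)[C@]3(C[C@H]1C)OC(=O)C(=C3OC)C(O[Si](CC)(CC)CC)[C@@H]4CS[C@H]([C@@H]5COC(C)(C)O5)[C@H]4[C@@H](C(=O)O)C/C=C/C[C@@H](O[Si](c6ccccc6)(c6ccccc6)C(C)(C)C)C/C=C/I
F8 | step 28 | E-alkenyl pinacol boronate from F7 | CC1=C[C@@H](C/C=C/B2OC(C)(C)C(C)(C)O2)[C@]3(C[C@H]1C)OC(=O)C(=C3OC)C(O[Si](CC)(CC)CC)[C@@H]4CS[C@H]([C@@H]5COC(C)(C)O5)[C@H]4[C@@H](C(=O)O)C/C=C/C[C@@H](O[Si](c6ccccc6)(c6ccccc6)C(C)(C)C)C/C=C/I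
F9 | step 12 | methyl (2E,4R)-4-[(4S)-2,2-dimethyl-1,3-dioxolan-4-yl]-4-[(triethylsilyl)oxy]but-2-enoate | COC(=O)/C=C/[C@@H](O[Si](CC)(CC)CC)[C@@H]1COC(C)(C)O1
F10 | step 12 | anti conjugate adduct: methyl 3-[3-(4-methoxybenzyloxy)prop-1-en-2-yl]-4-[(4S)-dioxolanyl]-4-[(triethylsilyl)oxy]butanoate | COC(=O)C[C@@H](C(=C)COCc2ccc(OC)cc2)[C@@H](O[Si](CC)(CC)CC)[C@@H]1COC(C)(C)O1
F11 | step 12 | primary alcohol from hydroboration of F10 (new CH centre as both epimers) | COC(=O)C[C@@H](C(CO)COCc2ccc(OC)cc2)[C@@H](O[Si](CC)(CC)CC)[C@@H]1COC(C)(C)O1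
F12 | step 12 | diol from F11 (Et3Si removed) | COC(=O)C[C@@H](C(CO)COCc2ccc(OC)cc2)[C@@H](O)[C@@H]1COC(C)(C)O1
F13 | step 12 | bis-mesylate of F12 | COC(=O)C[C@@H](C(COS(C)(=O)=O)COCc2ccc(OC)cc2)[C@@H](OS(C)(=O)=O)[C@@H]1COC(C)(C)O1
F14 | step 12 | methyl 2-[(2S,3S)-2-[(4S)-dioxolanyl]-4-[(4-methoxybenzyloxy)methyl]thiolan-3-yl]acetate (C4 epimers) | COC(=O)C[C@@H]1[C@@H]([C@@H]2COC(C)(C)O2)SCC1COCc1ccc(OC)cc1
F15 | step 12 | methyl 2-[(2S,3S)-2-[(4S)-dioxolanyl]-4-(hydroxymethyl)thiolan-3-yl]acetate (C4 epimers) | COC(=O)C[C@@H]1[C@@H]([C@@H]2COC(C)(C)O2)SCC1CO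
F16 | step 34 | diol ketone: 50 with the carbinol next to the tetronate oxidised | CC1=C[C@H]2C/C=C/C=C/C[C@H](O[Si](c5ccccc5)(c5ccccc5)C(C)(C)C)C/C=C/C[C@H](C)[C@@H]3[C@@H]([C@@H](O)CO)SC[C@H]3C(=O)C3=C(OC)[C@@]2(C[C@H]1C)OC3=O
F17 | step 34 | α-hydroxy acid from F16 | CC1=C[C@H]2C/C=C/C=C/C[C@H](O[Si](c5ccccc5)(c5ccccc5)C(C)(C)C)C/C=C/C[C@H](C)[C@@H]3[C@@H]([C@@H](O)C(=O)O)SC[C@H]3C(=O)C3=C(OC)[C@@]2(C[C@H]1C)OC3=O
F18 | step 34 | methyl ester of F17 | CC1=C[C@H]2C/C=C/C=C/C[C@H](O[Si](c5ccccc5)(c5ccccc5)C(C)(C)C)C/C=C/C[C@H](C)[C@@H]3[C@@H]([C@@H](O)C(=O)OC)SC[C@H]3C(=O)C3=C(OC)[C@@]2(C[C@H]1C)OC3=O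
F19 | step 34 | α-keto methyl ester | CC1=C[C@H]2C/C=C/C=C/C[C@H](O[Si](c5ccccc5)(c5ccccc5)C(C)(C)C)C/C=C/C[C@H](C)[C@@H]3[C@@H](C(=O)C(=O)OC)SC[C@H]3C(=O)C3=C(OC)[C@@]2(C[C@H]1C)OC3=O
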